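We want to know which species holds the largest share of the D charged when the flask is read at 2.0 h, and how large that share is.

| setting | eta | beta | flask |
|---|---|---|---|
| D | 22 mM | 35 mM | 16 mM |
| Z | 1.1 equiv (fed, over 2.0 h) | 1.1 equiv (fed, over 2.0 h) | 1.10 equiv (fed, over 2.0 h) |
| remark | run made earlier; the fed solution adds 0.10 times the starting volume | run made earlier; the fed solution adds 0.10 times the starting volume | the fed solution adds 0.10 times the starting volume |
| time |  |  | 2.0 h |

| run | time / h | X / % | D / % | G / % | Q / % | E / % | L / % |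
|---|---|---|---|---|---|---|---|
| eta | 0.200 | 7.6 | 87.2 | 0 | 0 | 3.2 | 0.6 |
| eta | 0.333 | 10.0 | 82.3 | 1.1 | 1.7 | 5.3 | 0 |
| eta | 0.667 | 12.1 | 70.0 | 4.6 | 1.4 | 14.5 | 1.5 |
| eta | 1.33 | 11.1 | 37.5 | 18.8 | 2.8 | 24.0 | 5.1 |
| eta | 2.50 | 4.0 | 0.2 | 47.4 | 4.1 | 24.1 | 18.2 |
| beta | 0.200 | 7.1 | 94.7 | 0.5 | 0 | 0.2 | 0.9 |
| beta | 0.667 | 6.1 | 80.5 | 2.3 | 3.0 | 7.3 | 1.8 |
| beta | 1.00 | 7.8 | 69.6 | 6.4 | 3.9 | 12.4 | 0.8 |
| beta | 1.50 | 9.0 | 55.1 | 14.1 | 3.3 | 14.6 | 4.5 |
| beta | 2.50 | 8.9 | 26.1 | 26.0 | 5.0 | 16.8 | 16.8 |

(scatter of a reading: 1 percentage point)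

- every charge counts on the volume at the start, and the solution that is fed holds the whole dose
- solid, in amounts per volume of the solution: D
- at the start none of D is in solution
- a reading or a percentage of L counts all its forms, free or not
- X means what is dissolved; the solid is not counted in it

* the largest share of what was charged as D, at 2.0 h belongs to (Q / E / X / G / L)
* the largest share itself, whichever of these holds it, in percent of the D charged

Let us follow one molecule of D: the order in which the species rise in the runs suggests that it waits in the solid, dissolves as X, and then passes through E into G, with a side road through Q into L. The wait comes first, so we read it first. The solid shrinks at 10.3 mM h⁻¹ in the eta run and at 10.3 mM h⁻¹ in the beta run, although their charges differ. We therefore take one pace, a zero-order supply of 10.3 mM h⁻¹. The dissolving fraction, the part of the charge that this pace dissolves per hour, is then 0.646 h⁻¹ in the flask, so we expect its solid to last about 1.55 h.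

Two extremes can be reckoned in the head. In the fast one, D stands as E at once. The last two eta readings put E into G at 1.02 h⁻¹, a lifetime of 0.984 h, and G reaches 86.9 %. In the slow one, the solid outlasts the reading, as in the eta run, whose solid needs 2.13 h. Amounts in mM then follow the pace, so the eta share of G interpolated to 2.0 h, 35.2 %, scales with the charges to 48.4 %.

By this reckoning a typical molecule reaching G by 2.0 h dissolved before about 1.02 h, earlier than our estimated end of the solid, so we place the flask near the slow extreme. We commit to G at about 48.4 %, above E at about 33.1 %, scaled the same way from the last eta reading. The forecast also names G, but at 42 %, lower than ours, holding that the lower charge “shifts everything further along”. The reading to watch is D at 1.00 h.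

The flask gives G at 50.1 %.

    Z + G → L (k = 0.00280 L mol⁻¹ s⁻¹)
    D ⇌ X, rate k2*(cs2 - [X]) while solid is left; crystals form when [X] > cs2 (solubility = 9.20 mM, k = 3.90 × 10⁻⁴ s⁻¹)
    X + Z ⇌ Q (K = 41.0 L mol⁻¹, k = 0.0260 L mol⁻¹ s⁻¹)
    Q → L (k = 3.20 × 10⁻⁴ s⁻¹)
    X ⇌ E (K = 17.0, k = 9.40 × 10⁻⁴ s⁻¹)
    E → G (k = 3.20 × 10⁻⁴ s⁻¹)
    Z + L ⇌ J, settled at all times (K = 32.0 L mol⁻¹)

At 1.00 h the flask holds 36.2 % of the D charged as solid, against 35.4 % from the dissolving fraction. With 40 mM of D and the recipe otherwise held, the same pace gives a dissolving fraction of 0.258 h⁻¹, which leaves 48.5 % of D at 2.00 h. That flask holds 48.2 % of D then, and its G stands at 17.1 %.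

The data come from a simulation for substances that don't exist.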